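A plateau cannot be reckoned from the ratio of the charges: if two nucleophiles compete for one intermediate, each uses itself up, and the ratio changes during the run. What can stay constant is the capture ratio s (a selectivity factor): ln(fraction of second nucleophile not captured) divided by ln(fraction of first nucleophile not captured). I take target and other capture product to add up to the substrate charged.

| flask | substrate | first nucleophile | second nucleophile | protic impurity | temperature | remark | time |
|---|---|---|---|---|---|---|---|
| Tuesday's | 0.074 M | 0.95 equiv | 0.60 equiv | 0.48 M | 25 °C | run made earlier |  |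
| Saturday's | 0.40 M | 0.95 equiv | 0.60 equiv | 0.48 M | 65 °C | run made earlier |  |
| Sunday's | 0.48 M | 0.95 equiv | 0.34 equiv | 0.48 M | 25 °C | run made earlier |  |
| midnight | 0.48 M | 0.950 equiv | 0.600 equiv | 0.480 M | 60 °C |  | 12 min |
| winter | 0.48 M | 0.640 equiv | 0.600 equiv | 0.480 M | 100 °C |  | 12 min |
| noon | 0.30 M | 1.40 equiv | 0.150 equiv | 0.480 M | 60 °C |  | 12 min |
| summer | 0.12 M | 0.950 equiv | 0.300 equiv | 0.480 M | 30 °C |  | 12 min |

| run | time / min | target / % |
|---|---|---|
| Tuesday's | 4.00 | 47 |
| Tuesday's | 6.00 | 50 |
| Tuesday's | 12.0 | 50 |
| Tuesday's | 15.0 | 55 |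
| Tuesday's | 30.0 | 53 |
| Tuesday's | 50.0 | 55 |
| Saturday's | 1.33 | 51 |
| Saturday's | 3.00 | 48 |
| Saturday's | 4.00 | 47 |
| Saturday's | 6.00 | 47 |
| Saturday's | 8.00 | 53 |
| Sunday's | 4.00 | 59 |
| Sunday's | 8.00 | 70 |
| Sunday's | 15.0 | 68 |
| Sunday's | 25.0 | 70 |
| Sunday's | 50.0 | 66 |

(readings scatter by 2 percentage points)

- the flasks put in order of amount of target, in percent of the substrate charged, best first, at 12 min (midnight / winter / noon / summer)
- the same order at 40 s (midnight / winter / noon / summer)
- the amount of target, in percent of the substrate charged of the flask you put first, at 12 min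
- the amount of target, in percent of the substrate charged of the flask you put last, at 12 min

- the numbers in the tables scatter with a standard deviation of 2 percentage points

Which numbers must I know well?

1. Time. Saturday's readings are flat from 1.33 min. Sunday's plateau reads 68.5 %, and its first reading then gives a pace of 0.494 min⁻¹ at 25 °C. The summer flask runs at 30 °C; taking a doubling of the pace per 10 degrees, I put its pace at about 0.698 min⁻¹. So I expect plateaus by 12 min, but at 40 s the summer flask has about 37.2 % of its way behind it. I guess the hot flasks are finished by then.

2. The ratio at low temperature. Sunday gives 2.04. Tuesday, with plateau 54.3 %, gives 1.69. I carry that gap as error and leave the impurity out.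

3. Noon hardly cares. Its 0.150 equiv of second nucleophile takes at most that much substrate, so noon stands at 85.0 % or above. One round gives 88.1 % with the lower ratio and 87.2 % with the higher.

4. Midnight and winter do care, with their 0.600 equiv. So I need the ratio near their temperature. Saturday's plateau of 49.2 % gives the capture ratio 2.57, higher than Sunday's.

5. Going round, putting each answer back in: noon runs 85.0 %, 86.4 %, 86.3 %. Winter at this ratio runs 44.8 %, 42.7 %, 43.5 %, and its heat should push it lower. Midnight sits near 49.2 %. Summer, at Sunday's ratio, gives 72.0 %, so about 26.8 % at 40 s, which puts it last then.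

The forecast reads noon > summer > midnight > winter and noon > midnight > winter > summer, with 86 % and 43 %, on the ground that yield is “set by competition for the intermediate, with the nucleophiles depleting”.

The flasks give noon > summer > midnight > winter and noon > midnight > winter > summer, with 86.1 % and 40.2 %.

    substrate + intermediate → side product (k = 0.0267 M⁻¹ s⁻¹, Ea = 77.0 kJ mol⁻¹)
    second nucleophile + intermediate → other capture product (k = 64.0 M⁻¹ s⁻¹, Ea = 56.0 kJ mol⁻¹)
    first nucleophile + protic impurity → quenched reagent (k = 0.0307 M⁻¹ s⁻¹, Ea = 54.0 kJ mol⁻¹)
    substrate → intermediate (k = 0.204 s⁻¹, Ea = 75.0 kJ mol⁻¹)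
    first nucleophile + intermediate → target (k = 27.3 M⁻¹ s⁻¹, Ea = 39.0 kJ mol⁻¹)
    (constants at 60 °C)

Winter's target falls short partly through the path from second nucleophile + intermediate to other capture product: with that path taken away, winter gives 62.7 % against 40.2 %, which is 38 % of what is missing. Winter's own ratio, from 0.75 % of second nucleophile left and its target, is 4.94, above Saturday's 2.57. Carried to winter's neighbour with 1.10 equiv of first nucleophile, rounds from 40.2 % run 46.3 %, 44.0 %, 44.8 %, and that flask stands at 44.8 %.

Readings and results come from a simulation with made-up constants; scatter was added.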